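**Strategy.** Xestin A is cut at the O2–C3 bond of its 3,6-dihydro-1,2-dioxine ring. C3 is β to the C1 ester carbonyl and bound to peroxide oxygen O2, so the ring can be closed by conjugate addition of a hydroperoxide, while the C6 peroxyketal stays adjustable under acid. In one operation a chiral squaramide–amine catalyst should turn an achiral, open-chain (2E,4Z)-6,6-bis(hydroperoxy) dienoate into the (3R)-configured cyclic peroxide, forming the ring and the only stereocentre that cannot be corrected later. The precursor is assembled in five steps from furan, 1,6-dibromohexane, codlemone and a stabilised ylide; a final acid-mediated methanol exchange sets C6.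

Key step: step 6

Remark on the structures: the target is (3R,6R), with the C6 methoxy group cis to the C3 acetate arm and thirteen methylenes between C6 and the (E,E)-diene. Target, precursor and cyclised product are mutually consistent, so no structure was altered.

Assumption: the sense of induction of the squaramide cannot be predicted; both pseudoenantiomeric catalysts (quinine and quinidine series) are available, and the one that delivers (3R) is meant wherever the catalyst is named.

Design remarks:
- The C18 side chain is built without protecting groups by joining a furan-terminated C6 bromide to codlemone tosylate.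
- The furan is opened with singlet oxygen, which discriminates between the furan and the remote diene.
- The bis-hydroperoxide is made and handled amine-free until the catalyst is added.

**Step 1**
Reactants: 1 furan; 2 1,6-dibromohexane
Product: 4 2-(6-bromohexyl)furan, via 2-furyllithium 3 (not isolated)
Conditions: n-BuLi, THF, −78 → 0 °C; then 2 (3 equiv), −78 °C → rt
Reagents that add atoms: none
Why: α-Lithiation of furan followed by SN2 alkylation of the 2-furyllithium with a primary bromide is routine heteroaryllithium chemistry, and the excess of the symmetrical dibromide should hold back double substitution.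

**Step 2**
Reactants: 5 (8E,10E)-dodeca-8,10-dien-1-ol (codlemone)
Product: 6 (8E,10E)-dodeca-8,10-dien-1-yl 4-methylbenzenesulfonate
Conditions: TsCl, Et3N, DMAP (cat.), CH2Cl2, 0 °C → rt
Reagents that add atoms: p-toluenesulfonyl chloride, Cc1ccc(cc1)S(=O)(=O)Cl
Why: Sulfonylation of a primary alcohol under amine base is routine and leaves the remote (E,E)-diene untouched.

**Step 3**
Reactants: 4 2-(6-bromohexyl)furan; 6 (8E,10E)-dodeca-8,10-dien-1-yl 4-methylbenzenesulfonate
Product: 8 2-[(14E,16E)-octadeca-14,16-dien-1-yl]furan, via furylhexylmagnesium bromide 7 (not isolated)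
Conditions: 4, Mg, THF, rt → 40 °C; then 6, Li2CuCl4 (cat.), THF, −78 °C → rt
Reagents that add atoms: none
Why: A Li2CuCl4-catalysed sp3–sp3 cross-coupling of a primary alkyl Grignard reagent with a primary tosylate should join the C6 and C12 pieces without touching the furan or the diene, whose geometry is not involved.

**Step 4**
Reactants: 8 2-[(14E,16E)-octadeca-14,16-dien-1-yl]furan; 9 methyl (triphenylphosphoranylidene)acetate
Product: 12 methyl (2E,4Z,20E,22E)-6-oxotetracosa-2,4,20,22-tetraenoate, via furan endoperoxide 10 (not isolated), via cis-4-oxo-2-enal 11 (not isolated)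
Conditions: O2, hν (visible), tetraphenylporphyrin (cat.), CH2Cl2, −78 °C; Me2S, −78 → 0 °C; then 9, 0 °C → rt, dark
Reagents that add atoms: dioxygen, O=O
Why: Singlet oxygen should add in a [4+2] cycloaddition to the electron-rich furan far faster than to the acyclic diene, reductive cleavage of the endoperoxide by Me2S unveils the cis-4-oxo-2-enal with the Z geometry inherited from the ring, and the stabilised ylide then olefinates only the aldehyde in an E-selective Wittig reaction.

**Step 5**
Reactants: 12 methyl (2E,4Z,20E,22E)-6-oxotetracosa-2,4,20,22-tetraenoate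
Product: 13 methyl (2E,4Z,20E,22E)-6,6-dihydroperoxytetracosa-2,4,20,22-tetraenoate
Conditions: 50% aq. H2O2 (excess), CSA (cat.), MeCN–CH2Cl2, 0 °C, dark; cold NaHCO3 work-up, used promptly
Reagents that add atoms: hydrogen peroxide, OO
Why: Acid-catalysed peroxyketalisation of the ketone (gem-dihydroperoxide formation via the hydroperoxy hemiketal and a peroxycarbenium ion) should be driven by excess H2O2, while the acidic, amine-free medium keeps the neutral hydroperoxide from adding to the enoate and cold, dark conditions preserve the 4Z geometry.

**Step 6**
Reactants: 13 methyl (2E,4Z,20E,22E)-6,6-dihydroperoxytetracosa-2,4,20,22-tetraenoate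
Product: 14 methyl 2-[(3R)-6-hydroperoxy-6-[(14E,16E)-octadeca-14,16-dien-1-yl]-3,6-dihydro-1,2-dioxin-3-yl]acetate (both C6 epimers)
Conditions: 9-amino-9-deoxy-epi-quinine-derived 3,5-bis(trifluoromethyl)phenyl squaramide (10 mol%), toluene, −40 °C; cold filtration through SiO2
Reagents that add atoms: none
Why: Proposed new method: the quinuclidine nitrogen should reversibly deprotonate one of the two acidic geminal OOH groups while the squaramide NH pair hydrogen-bonds the C1 ester carbonyl, so that the peroxide oxygen is delivered to C3 of the 2E-enoate and the ester enolate is protonated at C2 by the ammonium ion or the second OOH before it can collapse to an epoxide; the closest known reaction types are amine-promoted intramolecular hydroperoxide conjugate additions giving 1,2-dioxanes and squaramide–amine-catalysed enantioselective intramolecular oxa-Michael additions. The 1,2-dioxine ring closes in a 6-exo-trig mode through the new O2–C3 bond. The C3 stereocentre is set by catalyst control of the enoate face, since the substrate is achiral; C6 also becomes stereogenic but is left uncontrolled because step 7 equilibrates it. Only enantiofacial selectivity is required: the 4Z alkene holds C6 and C3 on the same side so no other ring size is accessible, the two OOH groups are enantiotopic so the choice between them affects only the correctable C6 configuration, and C6 bears no hydrogen so Kornblum–DeLaMare fragmentation cannot start in the substrate. The cold silica filtration removes the amine before it can attack the C3–H of the product.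

**Step 7**
Reactants: 14 methyl 2-[(3R)-6-hydroperoxy-6-[(14E,16E)-octadeca-14,16-dien-1-yl]-3,6-dihydro-1,2-dioxin-3-yl]acetate
Product: 15 methyl 2-[(3R,6R)-6-methoxy-6-[(14E,16E)-octadeca-14,16-dien-1-yl]-3,6-dihydro-1,2-dioxin-3-yl]acetate (Xestin A)
Conditions: CSA (cat.), MeOH–CH2Cl2, 0 °C → rt
Reagents that add atoms: methanol, CO
Why: Acid-catalysed SN1 exchange at the peroxyketal carbon (loss of H2O2 to the O1-stabilised peroxycarbenium ion and capture by methanol) is reversible, so C6 should settle under thermodynamic control in the (6R) epimer with OMe pseudoaxial (anomeric effect of O1) and cis to the pseudoequatorial C3 arm, while C3 is not involved.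

**Compound list**
1 | furan | c1ccoc1 | starting material
2 | 1,6-dibromohexane | BrCCCCCCBr | starting material
3 | 2-furyllithium | [Li]c1ccco1 | intermediate (not isolated)
4 | 2-(6-bromohexyl)furan | BrCCCCCCc1ccco1 | intermediate
5 | (8E,10E)-dodeca-8,10-dien-1-ol (codlemone) | C/C=C/C=C/CCCCCCCO | starting material
6 | (8E,10E)-dodeca-8,10-dien-1-yl 4-methylbenzenesulfonate | C/C=C/C=C/CCCCCCCOS(=O)(=O)c1ccc(C)cc1 | intermediate
7 | [6-(furan-2-yl)hexyl]magnesium bromide | Br[Mg]CCCCCCc1ccco1 | intermediate (not isolated)
8 | 2-[(14E,16E)-octadeca-14,16-dien-1-yl]furan | C/C=C/C=C/CCCCCCCCCCCCCc1ccco1 | intermediate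
9 | methyl (triphenylphosphoranylidene)acetate | COC(=O)C=P(c1ccccc1)(c1ccccc1)c1ccccc1 | starting material
10 | 1-[(14E,16E)-octadeca-14,16-dien-1-yl]-2,3,7-trioxabicyclo[2.2.1]hept-5-ene (racemic furan endoperoxide) | C/C=C/C=C/CCCCCCCCCCCCCC12OOC(C=C1)O2 | intermediate (not isolated)
11 | (2Z,18E,20E)-4-oxodocosa-2,18,20-trienal | C/C=C/C=C/CCCCCCCCCCCCCC(=O)/C=C\C=O | intermediate (not isolated)
12 | methyl (2E,4Z,20E,22E)-6-oxotetracosa-2,4,20,22-tetraenoate | C/C=C/C=C/CCCCCCCCCCCCCC(=O)/C=C\C=C\C(=O)OC | intermediate
13 | methyl (2E,4Z,20E,22E)-6,6-dihydroperoxytetracosa-2,4,20,22-tetraenoate | C/C=C/C=C/CCCCCCCCCCCCCC(OO)(OO)/C=C\C=C\C(=O)OC | intermediate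
14 | methyl 2-[(3R)-6-hydroperoxy-6-[(14E,16E)-octadeca-14,16-dien-1-yl]-3,6-dihydro-1,2-dioxin-3-yl]acetate (both C6 epimers) | C/C=C/C=C/CCCCCCCCCCCCCC1(OO)C=C[C@@H](CC(=O)OC)OO1 | intermediate
15 | methyl 2-[(3R,6R)-6-methoxy-6-[(14E,16E)-octadeca-14,16-dien-1-yl]-3,6-dihydro-1,2-dioxin-3-yl]acetate (Xestin A) | C/C=C/C=C/CCCCCCCCCCCCC[C@]1(OC)C=C[C@@H](CC(=O)OC)OO1 | target

Total step count: 7
Longest linear sequence: 6 steps (step 1 or step 2, then steps 3–7)

**Steps most likely to fail**

1. Step 6. Possible failures are insufficient enantiofacial discrimination (including a racemic background closure), collapse of the β-peroxy enolate to a 2,3-epoxide, or amine-induced Kornblum–DeLaMare degradation of the product through its C3–H. The fallback gives up catalyst control in favour of resolution. Setting out from 13, closure with an achiral secondary amine (Et2NH in CF3CH2OH, the established amine-promoted intramolecular hydroperoxide conjugate addition) should give racemic methyl 2-[6-hydroperoxy-6-[(14E,16E)-octadeca-14,16-dien-1-yl]-3,6-dihydro-1,2-dioxin-3-yl]acetate F1. The conditions of step 7 then convert F1 into the racemate, that is 15 together with its enantiomer methyl 2-[(3S,6S)-6-methoxy-6-[(14E,16E)-octadeca-14,16-dien-1-yl]-3,6-dihydro-1,2-dioxin-3-yl]acetate F2. Preparative HPLC on a polysaccharide chiral stationary phase separates the two, and the route is rejoined at 15.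

2. Step 5. Possible failures are sluggish perhydrolysis of the conjugated ketone, acid-induced 4Z→4E isomerisation, or premature uncatalysed ring closure of the hydroperoxy hemiketal. The fallback accepts that closure instead of fighting it. Setting out from 12, neutral H2O2 in THF–CF3CH2OH (with a trace of amine only if closure stalls) is allowed to add to the ketone and cyclise in the same flask. This hydroperoxy hemiketal/peroxy-Michael cascade is established for (2E,4Z)-6-oxo-dienoates and should give racemic methyl 2-[6-hydroxy-6-[(14E,16E)-octadeca-14,16-dien-1-yl]-3,6-dihydro-1,2-dioxin-3-yl]acetate F3. CSA in methanol ketalises F3 to racemic 15 (15 plus the enantiomer F2 described above), which is resolved on a chiral phase as in the first fallback, rejoining the route at 15.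

3. Step 7. Possible failures are acid-induced heterolytic rearrangement of the exocyclic hydroperoxy ketal competing with simple ionisation, or only a weak thermodynamic preference between the C6 epimers. The fallback removes the exocyclic O–O bond before ketalisation. Setting out from 14, chemoselective reduction of the hydroperoxide with Me2S (the ring O1–O2 dialkyl peroxide is not touched) should give the peroxy hemiketal methyl 2-[(3R)-6-hydroxy-6-[(14E,16E)-octadeca-14,16-dien-1-yl]-3,6-dihydro-1,2-dioxin-3-yl]acetate F4. Acid-catalysed methyl ketalisation of such 1,2-dioxin-ols in methanol, with water as the leaving group, is the established entry to 6-methoxy-3,6-dihydro-1,2-dioxines and returns to the route at 15. The chromatographically separable C6 epimer is resubmitted to the equilibration.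

**Further compounds**
F1 | step 6 | methyl 2-[6-hydroperoxy-6-[(14E,16E)-octadeca-14,16-dien-1-yl]-3,6-dihydro-1,2-dioxin-3-yl]acetate (racemic) | C/C=C/C=C/CCCCCCCCCCCCCC1(OO)C=CC(CC(=O)OC)OO1
F2 | step 6 | methyl 2-[(3S,6S)-6-methoxy-6-[(14E,16E)-octadeca-14,16-dien-1-yl]-3,6-dihydro-1,2-dioxin-3-yl]acetate (enantiomer of 15) | C/C=C/C=C/CCCCCCCCCCCCC[C@@]1(OC)C=C[C@H](CC(=O)OC)OO1
F3 | step 5 | methyl 2-[6-hydroxy-6-[(14E,16E)-octadeca-14,16-dien-1-yl]-3,6-dihydro-1,2-dioxin-3-yl]acetate (racemic) | C/C=C/C=C/CCCCCCCCCCCCCC1(O)C=CC(CC(=O)OC)OO1
F4 | step 7 | methyl 2-[(3R)-6-hydroxy-6-[(14E,16E)-octadeca-14,16-dien-1-yl]-3,6-dihydro-1,2-dioxin-3-yl]acetate | C/C=C/C=C/CCCCCCCCCCCCCC1(O)C=C[C@@H](CC(=O)OC)OO1
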